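The route rests on the bond between C6 (the cyclobutane CH) and C11 (the quaternary carbon bearing CH2OAc). It ties the two one-carbon bridges, C4 and C6, of a bicyclo[3.1.1]heptane core together across the cyclobutane face opposite the C8–C10 ketone bridge. The core comes from an intramolecular keteniminium–alkene [2+2] cycloaddition that leaves C6 as a ketone. In the key step, iron-hydride hydrogen-atom transfer turns the 1,1-disubstituted alkene of the C4 side chain into the tertiary C11 radical, which closes the seven-membered ring C1–C2–C3–C4–C5–C6–C11 onto the C6 tosylhydrazone; loss of sulfinate and N2 leaves C6–H. One operation gives the ring, quaternary C11 and its methyl group.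

Key step: step 15

Remark (atom labels used in the names): C1 = CH–O-angeloyl, C2 = CH2, C3 = CH–OH, C4 = quaternary cyclobutane carbon (methyl C14), C5 and C7 = cyclobutane CH bridgeheads (C7 next to the ketone), C6 = cyclobutane CH bonded to C11, C8 = ketone carbon, C9 = CH2, C10 = CH(CH3) (methyl C15), C11 = quaternary carbon (methyl C13, C12H2–OAc). "Syn/anti" refers to the C8–C10 bridge.

Step 1
Reactants: 1 prop-2-yn-1-ol
Product: 3 (E)-3-iodo-2-methylprop-2-en-1-ol, via alkenylalane 2 (not isolated)
Conditions: AlMe3 (3 equiv), Cp2ZrCl2 (0.25 equiv), CH2Cl2, 0 to 23 °C; then I2, THF, −30 to 0 °C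
Reagents that add atoms: trimethylaluminium C[Al](C)C; iodine [I][I]
Why: Negishi zirconium-catalysed carboalumination adds methyl and aluminium syn across the alkyne (methyl on the internal carbon), and iodinolysis of the C–Al bond with retention should give the (E)-iodoalkene with iodine cis to methyl.

Step 2
Reactants: 3 (E)-3-iodo-2-methylprop-2-en-1-ol
Product: 4 (E)-tert-butyl[(3-iodo-2-methylprop-2-en-1-yl)oxy]dimethylsilane
Conditions: TBSCl, imidazole, CH2Cl2, 0 to 23 °C
Reagents that add atoms: tert-butyldimethylsilyl chloride CC(C)(C)[Si](C)(C)Cl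
Why: Standard silylation of the primary allylic alcohol protects the future C3 oxygen through the organometallic steps.

Step 3
Reactants: 4 (E)-tert-butyl[(3-iodo-2-methylprop-2-en-1-yl)oxy]dimethylsilane; 5 (R)-5-methoxy-3-methyl-5-oxopentanoic acid
Product: 9 methyl (3R,6E)-8-(tert-butyldimethylsilyloxy)-3,7-dimethyl-5-oxooct-6-enoate, via alkenyllithium 6 (not isolated), via alkenylzinc chloride 7 (not isolated), via acid chloride 8 (not isolated)
Conditions: 5, (COCl)2, DMF (cat.), CH2Cl2, 0 to 23 °C, then evaporation; 4, t-BuLi (2 equiv), Et2O, −78 °C, then ZnCl2, THF, −78 to 0 °C; then 8, Pd(PPh3)4 (5 mol%), THF, 0 to 23 °C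
Reagents that add atoms: none
Why: Negishi acylation: iodine–lithium exchange and transmetalation to zinc keep the alkene geometry, and Pd-catalysed coupling of the alkenylzinc with the acid chloride should give the (E)-enone without attack on the methyl ester or the C10 stereocentre.

Step 4
Reactants: 9 methyl (3R,6E)-8-(tert-butyldimethylsilyloxy)-3,7-dimethyl-5-oxooct-6-enoate
Product: 10 methyl (3R)-4-{2-[(1E)-3-(tert-butyldimethylsilyloxy)-2-methylprop-1-en-1-yl]-1,3-dioxolan-2-yl}-3-methylbutanoate
Conditions: 1,2-bis(trimethylsilyloxy)ethane (2 equiv), TMSOTf (5 mol%), CH2Cl2, −78 to −20 °C; pyridine quench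
Reagents that add atoms: 1,2-bis(trimethylsilyloxy)ethane C[Si](C)(C)OCCO[Si](C)(C)C
Why: Noyori ketalisation masks the C8 ketone under aprotic low-temperature conditions that neither move nor isomerise the double bond, which turns the enone into a nucleophilic trisubstituted alkene.

Step 5
Reactants: 10 methyl (3R)-4-{2-[(1E)-3-(tert-butyldimethylsilyloxy)-2-methylprop-1-en-1-yl]-1,3-dioxolan-2-yl}-3-methylbutanoate
Product: 11 (3R)-4-{2-[(1E)-3-(tert-butyldimethylsilyloxy)-2-methylprop-1-en-1-yl]-1,3-dioxolan-2-yl}-3-methyl-1-(pyrrolidin-1-yl)butan-1-one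
Conditions: pyrrolidine (5 equiv), 1,5,7-triazabicyclo[4.4.0]dec-5-ene (30 mol%), 70 °C
Reagents that add atoms: pyrrolidine C1CCNC1
Why: Base-catalysed aminolysis of the methyl ester gives the tertiary amide needed for keteniminium formation, the ketal preventing conjugate addition of the amine.

Step 6
Reactants: 11 (3R)-4-{2-[(1E)-3-(tert-butyldimethylsilyloxy)-2-methylprop-1-en-1-yl]-1,3-dioxolan-2-yl}-3-methyl-1-(pyrrolidin-1-yl)butan-1-one
Product: 14 bicyclo[3.1.1]heptan-6-one (C6 ketone; C8 dioxolane; C4 methyl syn and C4 CH2OTBS anti; C10 methyl on the C6 side), via keteniminium triflate 12 (not isolated), via cyclobutaniminium triflate 13 (not isolated)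
Conditions: Tf2O (1.1 equiv), 2,4,6-collidine (1.2 equiv), ClCH2CH2Cl (0.02 M), −25 °C then 80 °C; then H2O, 23 °C
Reagents that add atoms: water O
Why: Ghosez-type intramolecular keteniminium–alkene [2+2] cycloaddition: the electrophilic carbon C6 bonds to the alkene CH (C7) so that positive charge builds up on the disubstituted carbon C4, which gives the crossed bicyclo[3.1.1] skeleton; addition is suprafacial on the alkene, so the (E) geometry should place the C4 methyl syn and CH2OTBS anti, the C10 methyl should take the side of the C6 bridge to avoid the C4 methyl and thereby fix the absolute configuration of C4, C5 and C7, and hydrolysis of the iminium salt gives the cyclobutanone.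

Step 7
Reactants: 14 bicyclo[3.1.1]heptan-6-one with C4 CH2OTBS
Product: 15 primary alcohol (C3H2OH on C4; C6 ketone; C8 dioxolane)
Conditions: Bu4NF, AcOH, THF, 0 to 23 °C
Reagents that add atoms: none
Why: Fluoride cleaves the primary silyl ether, and the dioxolane and the cyclobutanone should be stable to buffered fluoride.

Step 8
Reactants: 15 primary alcohol
Product: 16 C3 aldehyde (formyl group on C4 anti; C6 ketone; C8 dioxolane)
Conditions: Dess–Martin periodinane, NaHCO3, CH2Cl2, 0 to 23 °C
Reagents that add atoms: none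
Why: Dess–Martin oxidation of the neopentyl primary alcohol gives an aldehyde that has no α-hydrogen and cannot epimerise.

Step 9
Reactants: 17 but-3-en-2-one
Product: 18 3-(hydroxymethyl)but-3-en-2-one
Conditions: formaldehyde (37% aq.), 1,4-diazabicyclo[2.2.2]octane (20 mol%), THF/H2O, 23 °C
Reagents that add atoms: formaldehyde C=O
Why: Morita–Baylis–Hillman reaction installs the hydroxymethyl group (future C12) on the α-carbon (future C11) of the enone.

Step 10
Reactants: 18 3-(hydroxymethyl)but-3-en-2-one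
Product: 19 3-[(tert-butyldimethylsilyloxy)methyl]but-3-en-2-one
Conditions: TBSCl, imidazole, CH2Cl2, 0 °C
Reagents that add atoms: tert-butyldimethylsilyl chloride CC(C)(C)[Si](C)(C)Cl
Why: Silylation protects the primary alcohol before enolisation of the methyl ketone.

Step 11
Reactants: 16 C3 aldehyde; 19 3-[(tert-butyldimethylsilyloxy)methyl]but-3-en-2-one
Product: 22 (3R)-β-hydroxy enone (chain C3H(OH)–C2H2–C1(=O)–C11(=CH2)–C12H2OTBS on C4), via boron enolate 20 (not isolated), via boron aldolate 21 (not isolated)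
Conditions: 19 (1.5 equiv), (−)-Ipc2BCl (1.6 equiv), Et3N (2 equiv), Et2O, 0 °C; then 16, −78 to −20 °C; then pH 7 buffer, MeOH, H2O2 (30% aq.), 0 °C
Reagents that add atoms: none
Why: Paterson boron aldol reaction: the diisopinocampheylboron enolate of the methyl ketone should add to the aldehyde only (not to the hindered cyclobutanone), and the chiral boron ligands, not the nearly symmetric bicycle, decide the face, the (−)-reagent being chosen for Re-face attack to give (R) at C3.

Step 12
Reactants: 22 (3R)-β-hydroxy enone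
Product: 23 (1R,3R)-anti-1,3-diol
Conditions: Me4NBH(OAc)3 (5 equiv), MeCN/AcOH 1:1, −30 °C
Reagents that add atoms: none
Why: Evans–Saksena reduction: the C3 alkoxyborohydride delivers hydride intramolecularly to the C1 ketone through a chair transition state, which should give the 1,3-anti diol ((R) at C1) and leave the undirected C6 ketone untouched.

Step 13
Reactants: 23 (1R,3R)-anti-1,3-diol
Product: 24 C1 angelate (C3 hydroxyl free)
Conditions: angelic acid (1.3 equiv), 2,4,6-trichlorobenzoyl chloride (1.3 equiv), Et3N, toluene, 23 °C; then 23, 60 °C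
Reagents that add atoms: angelic acid C/C=C(/C)C(=O)O
Why: Yamaguchi-type esterification through the preformed mixed anhydride (no DMAP) transfers the angeloyl group without Z to E isomerisation, and only the accessible allylic C1 hydroxyl should react because the C3 hydroxyl is neopentylic and shielded by the cyclobutane.

Step 14
Reactants: 24 C1 angelate
Product: 25 C6 N-tosylhydrazone of 24
Conditions: TsNHNH2 (1.1 equiv), MeOH, 23 °C
Reagents that add atoms: 4-methylbenzenesulfonohydrazide Cc1ccc(cc1)S(=O)(=O)NN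
Why: Condensation of the strained, electrophilic cyclobutanone, the only free ketone, with tosylhydrazide gives the hydrazone that serves as radical acceptor.

Step 15
Reactants: 25 C6 N-tosylhydrazone
Product: 28 tricyclic angelate (C6–C11 bond formed; C6–H syn; C11 with methyl C13 and C12H2OTBS; C8 dioxolane; C3 hydroxyl free), via cyclised tosylhydrazide 26 (not isolated), via diazene 27 (not isolated)
Conditions: Fe(acac)3 (0.5 equiv), PhSiH3 (3 equiv), EtOH (0.005 M), 60 °C; then NaOAc (5 equiv), 80 °C
Reagents that add atoms: none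
Why: Iron-hydride hydrogen-atom transfer to the terminal CH2 of the 1,1-disubstituted alkene (which becomes the C13 methyl) gives the tertiary C11 radical, this adds to the carbon of the C6 N-tosylhydrazone, the hydrazinyl radical is reduced to hydrazide 26, and NaOAc then eliminates p-toluenesulfinate to diazene 27, which loses N2 and leaves hydrogen on C6. The closest known reaction types are the iron-hydride-initiated reductive coupling of alkenes with N-sulfonylhydrazones (intra- and intermolecular) and the Caglioti-type breakdown of N-alkyl-N'-sulfonylhydrazides to alkanes. Only the seven-membered ring C1–C2–C3–C4–C5–C6–C11 is closed, in a 7-exo-trig radical mode (the hydrazone nitrogen stays outside the ring), and the strain released when the sp2 cyclobutane carbon C6 becomes sp3 helps the addition. C6 is controlled by the ring itself, since the C4 side chain can reach C6 only from the face anti to the C8–C10 bridge, so C11 ends on that face and the hydrogen that replaces nitrogen must be syn; C11 is controlled by the adjacent C1 stereocentre, the larger CH2OTBS group going trans to the C1 acyloxy group in the chair-like transition state and the new methyl cis to it. The step needs ring closure to outrun reduction of the tertiary radical and 1,5-hydrogen transfer from C3–H, and it needs hydrogen-atom transfer to the electron-rich 1,1-disubstituted alkene and not to the angelate; the cis-1,3 (pseudo-diaxial) placement of chain and hydrazone on the cyclobutane, high dilution, and the electron-poor trisubstituted angelate double bond should secure this.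

Step 16
Reactants: 28 tricyclic angelate
Product: 29 C12 primary alcohol with C8 ketone (deacetyl target)
Conditions: HCl (2 M aq.)/THF 1:3, 23 °C
Reagents that add atoms: water O
Why: Aqueous acid hydrolyses the dioxolane to the C8 ketone and cleaves the primary silyl ether in one operation, while the angelate and the C3 hydroxyl are inert and the bridgehead C7 cannot epimerise.

Step 17
Reactants: 29 C12 primary alcohol with C8 ketone
Product: 30 CNP0212099.1 (target)
Conditions: Ac2O (1.2 equiv), pyridine, CH2Cl2, 0 °C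
Reagents that add atoms: acetic anhydride CC(=O)OC(C)=O
Why: Acetylation of the primary C12 hydroxyl should be much faster than that of the hindered secondary C3 hydroxyl, which gives the target.

Compound list
1 | prop-2-yn-1-ol | C#CCO | starting material
2 | alkenylalane: (E)-dimethyl[3-(dimethylalumanyloxy)-2-methylprop-1-en-1-yl]alumane (Al cis to methyl) | C[Al](C)/C=C(\C)CO[Al](C)C | intermediate
3 | (E)-3-iodo-2-methylprop-2-en-1-ol (iodine cis to methyl) | OC/C(C)=C/I | intermediate
4 | (E)-tert-butyl[(3-iodo-2-methylprop-2-en-1-yl)oxy]dimethylsilane | CC(C)(C)[Si](C)(C)OC/C(C)=C/I | intermediate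
5 | (R)-5-methoxy-3-methyl-5-oxopentanoic acid (methyl hydrogen (R)-3-methylglutarate) | COC(=O)C[C@H](C)CC(=O)O | starting material
6 | alkenyllithium: (E)-[3-(tert-butyldimethylsilyloxy)-2-methylprop-1-en-1-yl]lithium | CC(C)(C)[Si](C)(C)OC/C(C)=C/[Li] | intermediate
7 | alkenylzinc chloride: (E)-[3-(tert-butyldimethylsilyloxy)-2-methylprop-1-en-1-yl]zinc chloride | CC(C)(C)[Si](C)(C)OC/C(C)=C/[Zn]Cl | intermediate
8 | acid chloride: methyl (S)-5-chloro-3-methyl-5-oxopentanoate | COC(=O)C[C@H](C)CC(=O)Cl | intermediate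
9 | methyl (3R,6E)-8-(tert-butyldimethylsilyloxy)-3,7-dimethyl-5-oxooct-6-enoate | COC(=O)C[C@H](C)CC(=O)/C=C(\C)CO[Si](C)(C)C(C)(C)C | intermediate
10 | methyl (3R)-4-{2-[(1E)-3-(tert-butyldimethylsilyloxy)-2-methylprop-1-en-1-yl]-1,3-dioxolan-2-yl}-3-methylbutanoate | COC(=O)C[C@H](C)CC1(OCCO1)/C=C(\C)CO[Si](C)(C)C(C)(C)C | intermediate
11 | (3R)-4-{2-[(1E)-3-(tert-butyldimethylsilyloxy)-2-methylprop-1-en-1-yl]-1,3-dioxolan-2-yl}-3-methyl-1-(pyrrolidin-1-yl)butan-1-one | O=C(C[C@H](C)CC1(OCCO1)/C=C(\C)CO[Si](C)(C)C(C)(C)C)N1CCCC1 | intermediate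
12 | keteniminium triflate of 11 (C6=C5 ketene-type cumulene, N-pyrrolidinium) | C(=[N+]1CCCC1)=C[C@H](C)CC1(OCCO1)/C=C(\C)CO[Si](C)(C)C(C)(C)C.[O-]S(=O)(=O)C(F)(F)F | intermediate
13 | cyclobutaniminium triflate (bicyclo[3.1.1]heptane with C6=N+ pyrrolidinium; C4 methyl syn, CH2OTBS anti; C8 dioxolane) | CC(C)(C)[Si](C)(C)OC[C@]1(C)[C@@H]2C(=[N+]3CCCC3)[C@H]1C3(OCCO3)C[C@H]2C.[O-]S(=O)(=O)C(F)(F)F | intermediate
14 | 7-[(tert-butyldimethylsilyloxy)methyl]-4,7-dimethylspiro[bicyclo[3.1.1]heptane-2,2'-[1,3]dioxolan]-6-one (C6 ketone; C4 methyl syn, CH2OTBS anti; C10 (R) methyl on the C6 side) | CC(C)(C)[Si](C)(C)OC[C@]1(C)[C@@H]2C(=O)[C@H]1C3(OCCO3)C[C@H]2C | intermediate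
15 | 7-(hydroxymethyl)-4,7-dimethylspiro[bicyclo[3.1.1]heptane-2,2'-[1,3]dioxolan]-6-one (same configuration as 14) | OC[C@]1(C)[C@@H]2C(=O)[C@H]1C3(OCCO3)C[C@H]2C | intermediate
16 | 4,7-dimethyl-6-oxospiro[bicyclo[3.1.1]heptane-2,2'-[1,3]dioxolane]-7-carbaldehyde (formyl anti, methyl syn) | O=C[C@]1(C)[C@@H]2C(=O)[C@H]1C3(OCCO3)C[C@H]2C | intermediate
17 | but-3-en-2-one | CC(=O)C=C | starting material
18 | 3-(hydroxymethyl)but-3-en-2-one | CC(=O)C(=C)CO | intermediate
19 | 3-[(tert-butyldimethylsilyloxy)methyl]but-3-en-2-one | CC(=O)C(=C)CO[Si](C)(C)C(C)(C)C | intermediate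
20 | boron enolate: diisopinocampheylboron dienolate of 19 (Ipc groups from (+)-α-pinene) | C=C(OB([C@@H]1C[C@@H]2C[C@H]([C@H]1C)C2(C)C)[C@@H]1C[C@@H]2C[C@H]([C@H]1C)C2(C)C)C(=C)CO[Si](C)(C)C(C)(C)C | intermediate
21 | boron aldolate: C3 O-diisopinocampheylboryl derivative of 22 | C=C(CO[Si](C)(C)C(C)(C)C)C(=O)C[C@@H](OB([C@@H]1C[C@@H]2C[C@H]([C@H]1C)C2(C)C)[C@@H]1C[C@@H]2C[C@H]([C@H]1C)C2(C)C)[C@]1(C)[C@@H]2C(=O)[C@H]1C3(OCCO3)C[C@H]2C | intermediate
22 | (3R)-β-hydroxy enone: C4 bears (anti) the chain C3H(OH)–C2H2–C1(=O)–C11(=CH2)–C12H2OTBS; C6 ketone; C8 dioxolane | C=C(CO[Si](C)(C)C(C)(C)C)C(=O)C[C@@H](O)[C@]1(C)[C@@H]2C(=O)[C@H]1C3(OCCO3)C[C@H]2C | intermediate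
23 | (1R,3R)-anti-1,3-diol of 22 (C1 allylic carbinol) | O[C@@H](C(=C)CO[Si](C)(C)C(C)(C)C)C[C@@H](O)[C@]1(C)[C@@H]2C(=O)[C@H]1C3(OCCO3)C[C@H]2C | intermediate
24 | C1 (Z)-2-methylbut-2-enoate (angelate) of 23, C3 hydroxyl free | C/C=C(/C)C(=O)O[C@@H](C(=C)CO[Si](C)(C)C(C)(C)C)C[C@@H](O)[C@]1(C)[C@@H]2C(=O)[C@H]1C3(OCCO3)C[C@H]2C | intermediate
25 | C6 N-tosylhydrazone of 24 | C/C=C(/C)C(=O)O[C@@H](C(=C)CO[Si](C)(C)C(C)(C)C)C[C@@H](O)[C@]1(C)[C@@H]2C(=NNS(=O)(=O)c3ccc(C)cc3)[C@H]1C3(OCCO3)C[C@H]2C | intermediate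
26 | cyclised tosylhydrazide: tricycle with C6–C11 bond, C6–NH–NHTs syn, C11 (S) with methyl and CH2OTBS | C/C=C(/C)C(=O)O[C@@H]1C[C@@H](O)[C@]2(C)[C@@H]3[C@]([C@H]2C4(OCCO4)C[C@H]3C)(NNS(=O)(=O)c5ccc(C)cc5)[C@@]1(C)CO[Si](C)(C)C(C)(C)C | intermediate
27 | diazene: tricycle with C6–N=NH | C/C=C(/C)C(=O)O[C@@H]1C[C@@H](O)[C@]2(C)[C@@H]3[C@]([C@H]2C4(OCCO4)C[C@H]3C)(N=N)[C@@]1(C)CO[Si](C)(C)C(C)(C)C | intermediate
28 | tricyclic angelate: target skeleton with C8 as 1,3-dioxolane and C12 as OTBS; C1 (R) O-angeloyl, C3 (R) OH, C11 (S), C6–H syn | C/C=C(/C)C(=O)O[C@@H]1C[C@@H](O)[C@]2(C)[C@@H]3[C@@H]([C@H]2C4(OCCO4)C[C@H]3C)[C@@]1(C)CO[Si](C)(C)C(C)(C)C | intermediate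
29 | deacetyl target: C8 ketone, C12H2OH, C1 O-angeloyl, C3 OH | C/C=C(/C)C(=O)O[C@@H]1C[C@@H](O)[C@]2(C)[C@@H]3[C@@H]([C@H]2C(=O)C[C@H]3C)[C@@]1(C)CO | intermediate
30 | CNP0212099.1: C1 O-angeloyl, C3 OH, C12 O-acetyl, C8 ketone (C1 R, C3 R, C4 R, C5 S, C6 S, C7 R, C10 R, C11 S in the labels above) | C/C=C(/C)C(=O)O[C@@H]1C[C@@H](O)[C@]2(C)[C@@H]3[C@@H]([C@H]2C(=O)C[C@H]3C)[C@@]1(C)COC(C)=O | target

Total step count: 17. Longest linear sequence: 15 steps (steps 1–8 and 11–17; steps 9 and 10 make the side-chain ketone 19).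

Steps most likely to fail

1. Step 15. The 7-exo addition of the hindered tertiary C11 radical to the fully substituted C6 carbon may be slower than simple reduction of the radical (net hydrogenation of the alkene) or hydrogen transfer from C3–H, and facial control at C11 by C1 may be weak. The fallback adds the radical to the C=O group and removes the oxygen in separate steps. It sets out from 24.
   - Silylation of the C3 hydroxyl (Et3SiOTf, 2,6-lutidine) should give the C3 triethylsilyl ether F1.
   - Iron-hydride alkene–ketone reductive cyclisation (Fe(acac)3, PhSiH3, EtOH, 60 °C) should close the same C6–C11 bond onto the cyclobutanone and give the tertiary C6 alcohol F2.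
   - Acylation with methyl chlorooxoacetate (DMAP, pyridine) should give the C6 methyl oxalate F3.
   - Barton-type radical deoxygenation (Bu3SnH, AIBN, toluene, 110 °C) should give the C3-silylated tricycle F4, in which the hydrogen at C6 is again forced syn.
   - F4 is taken through the conditions of step 16, which also remove the triethylsilyl group, and the route is rejoined at 29.

2. Step 6. The keteniminium ion may be captured by a dioxolane oxygen, the ketal or silyl ether may be lost under the acidic conditions, or regio- and stereocontrol may erode in a stepwise cationic closure. The fallback uses a neutral ketene in place of the cation. It sets out from 10.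
   - Saponification (LiOH, THF/H2O; NaH2PO4 work-up) should give the carboxylic acid F5.
   - (COCl)2 should give the acid chloride F6.
   - Slow addition to Et3N in toluene at 110 °C under high dilution should generate the ketene F7, whose thermal intramolecular ketene–alkene [2+2] cycloaddition should give 14 directly with the same regio- and stereochemical logic.

3. Step 11. Addition of the boron enolate to the neopentyl aldehyde may be slow or poorly face-selective, attack at the cyclobutanone may compete, or the product may undergo retro-aldol cleavage on work-up. The fallback replaces the aldol by allylation and oxidation. It sets out from 16.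
   - Brown allylation with (+)-Ipc2B(allyl) (Et2O, −78 °C; H2O2 work-up) should give the (R)-homoallylic alcohol F8.
   - Ozonolysis (O3, CH2Cl2, −78 °C; PPh3) should give the β-hydroxy aldehyde F9.
   - Nozaki–Hiyama–Kishi coupling with tert-butyl[(2-iodoprop-2-en-1-yl)oxy]dimethylsilane (CrCl2, NiCl2 cat., DMSO) should give the allylic alcohol F10 as a mixture of C1 epimers.
   - MnO2 should oxidise only the allylic hydroxyl and return the β-hydroxy enone 22.

Further compounds
F1 | step 15 | C3 triethylsilyl ether of 24 | C/C=C(/C)C(=O)O[C@@H](C(=C)CO[Si](C)(C)C(C)(C)C)C[C@@H](O[Si](CC)(CC)CC)[C@]1(C)[C@@H]2C(=O)[C@H]1C3(OCCO3)C[C@H]2C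
F2 | step 15 | tertiary C6 alcohol (tricycle, C6–OH syn, C3 OTES) | C/C=C(/C)C(=O)O[C@@H]1C[C@@H](O[Si](CC)(CC)CC)[C@]2(C)[C@@H]3[C@]([C@H]2C4(OCCO4)C[C@H]3C)(O)[C@@]1(C)CO[Si](C)(C)C(C)(C)C
F3 | step 15 | C6 methyl oxalate of F2 | C/C=C(/C)C(=O)O[C@@H]1C[C@@H](O[Si](CC)(CC)CC)[C@]2(C)[C@@H]3[C@]([C@H]2C4(OCCO4)C[C@H]3C)(OC(=O)C(=O)OC)[C@@]1(C)CO[Si](C)(C)C(C)(C)C
F4 | step 15 | C3 triethylsilyl ether of 28 | C/C=C(/C)C(=O)O[C@@H]1C[C@@H](O[Si](CC)(CC)CC)[C@]2(C)[C@@H]3[C@@H]([C@H]2C4(OCCO4)C[C@H]3C)[C@@]1(C)CO[Si](C)(C)C(C)(C)C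
F5 | step 6 | (3R)-4-{2-[(1E)-3-(tert-butyldimethylsilyloxy)-2-methylprop-1-en-1-yl]-1,3-dioxolan-2-yl}-3-methylbutanoic acid | OC(=O)C[C@H](C)CC1(OCCO1)/C=C(\C)CO[Si](C)(C)C(C)(C)C
F6 | step 6 | acid chloride of F5 | ClC(=O)C[C@H](C)CC1(OCCO1)/C=C(\C)CO[Si](C)(C)C(C)(C)C
F7 | step 6 | ketene from F6 | O=C=C[C@H](C)CC1(OCCO1)/C=C(\C)CO[Si](C)(C)C(C)(C)C
F8 | step 11 | (R)-homoallylic alcohol (C3H(OH)–CH2–CH=CH2 on C4) | C=CC[C@@H](O)[C@]1(C)[C@@H]2C(=O)[C@H]1C3(OCCO3)C[C@H]2C
F9 | step 11 | β-hydroxy aldehyde (C3H(OH)–C2H2–C1HO on C4) | O=CC[C@@H](O)[C@]1(C)[C@@H]2C(=O)[C@H]1C3(OCCO3)C[C@H]2C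
F10 | step 11 | allylic alcohol, C1 epimer mixture (C1H(OH)–C11(=CH2)–CH2OTBS) | C=C(CO[Si](C)(C)C(C)(C)C)C(O)C[C@@H](O)[C@]1(C)[C@@H]2C(=O)[C@H]1C3(OCCO3)C[C@H]2C
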